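South-east has a close neighbour in north-east, with the same charge and the same 50 s, but a flow tank in place of a closed flask, and I asked why the two should end apart.

| flask | substrate | other conformer | time | remark |
|---|---|---|---|---|
| east | 0.52 M | 0.500 equiv (fed, over 50.0 s) | 50 s | a stirred flask in which other conformer is dosed at a steady rate over 50.0 s without added volume, worked up at 50 s |
| south-east | 0.52 M | 0.500 equiv | 50 s | a closed flask charged with all of it at once and left for 50 s |
| north | 0.52 M | 0.500 equiv |  | a single well-mixed tank run continuously and read at steady state, 150 s in it on average |
| north-east | 0.52 M | 0.500 equiv |  | one stirred flow tank at steady state, fed with the mixture as stated, mean residence time 50 s |

    substrate ⇌ other conformer (K1 = 0.888, k1 = 0.115 /s)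
    substrate ⇌ target (K2 = 4.78, k2 = 0.375 /s)
    other conformer → isomer of the product (k3 = 71.9 /s)
    substrate → decomposition product (k4 = 1.87 × 10⁻⁴ /s)
    2 substrate → self-condensation product (k5 = 0.127 /M/s)

- the set-up with the highest share of target in all that became target or isomer of the product, at the outlet or at the end ("none" if the first two lie within 2 percentage points) (east / south-east / north / north-east / none)
- share of target in all that became target or isomer of the product, at the outlet or at the end, east
- share of target in all that became target or isomer of the product, at the outlet or at the end, south-east
- share of target in all that became target or isomer of the product, at the outlet or at the end, north
- share of target in all that became target or isomer of the product, at the outlet or at the end, north-east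

- percentages count the substrate that a species holds: one self-condensation product counts as two
- a step written with two of one species runs at k times the square of its concentration and takes two of it each time
- the stated concentrations are those of everything mixed, before any reaction; amounts are the same in each set-up
- the feed brings no volume worth counting
- run time (east): 50 s

1. Other conformer went on to isomer of the product at 71.9 /s, far faster than it returned to substrate at 0.130 /s. So I counted conformer formed as isomer formed, and I expected east and south-east to end alike.

2. That left two linear balances, for substrate and target. Substrate left at 0.490 /s, and target returned to it at 0.0785 /s.

3. I integrated these in closed form and got two exponentials. Their decay constants have the sum 0.568 /s, and their product equals the rate constant of step 1 times the return constant of target, so the smaller is 0.0163 /s. I call it the drain constant λ, the first-order rate at which target leaks back through substrate into isomer of the product.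

4. I left self-condensation out, so my reckoning gave surviving fractions of target, not shares.

5. In the closed flask south-east, target faced the drain for the full time t, and exp(−λt) gave 0.442.

6. In the tank north-east, 50 s was a mean residence time τ. Averaging the exponential over a tank's spread of times gave one over one plus λτ, or 0.550, which is more than in south-east.

7. North, with 150 s, gave 0.290, the lowest of the three. My order was north-east, then the closed flask, then north.

8. The forecast named north-east, with 19.3% for east, 19.3% for south-east, 13.2% for north and 25.2% for north-east. Its grounds included this: “Target then drains back through substrate at about 0.017 s⁻¹.” It gave shares from hand stepping and tank balances, where my reckoning gave an order.

9. The simulation gave north-east, with 19.8% for east, 19.8% for south-east, 13.2% for north and 25.2% for north-east. South-east at 50 s held 69.8% of the charge as isomer of the product and 2.83% as substrate, so its share put target at 17.3%. Over 450 s more, the drain leaves 6.40 × 10⁻⁴ of that target. Counting the rest of target and substrate into isomer, I got a share of 0.0123%. South-east left to 500 s gave 0.0119%.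

Its constants come from no measurement; no experiment stands behind them.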